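The birch run stops early: its product reads 4 % at 6.00 min and still 4 % at 15.0 min, in a flask charged with more impurity than precatalyst. The elm run, with less impurity than precatalyst, climbs after an induction period from 7 % at 8.00 min to 25 % at 15.0 min, a reading of 0.0257 /min of the substrate charge. Both runs read as a titration of the catalyst, in which each impurity removes one catalyst for good.

the same everywhere: substrate 0.10 M

| run | reagent | precatalyst | impurity | temperature | remark | time |
|---|---|---|---|---|---|---|
| elm | 0.20 M (in portions, 4) | 0.30 mM | 0.11 mM | 10 °C | run made earlier; portions every 10 min |  |
| birch | 0.20 M (in portions, 4) | 0.20 mM | 0.22 mM | 10 °C | run made earlier; portions every 10 min |  |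
| delta | 0.200 M (in portions, 4) | 0.20 mM | 0.11 mM |  | at 10 °C until 20 min, from then on at 35 °C; the portions of reagent follow each other after 10 min, the first at the start | 40 min |
| eta | 0.300 M (in portions, 4) | 0.20 mM | 0.11 mM |  | at 35 °C throughout; the portions of reagent follow each other after 10 min, the first at the start | 12 min |

- elm (time / min: product / %, substrate / %): 3.00: 5, 102; 6.00: 4, 93; 8.00: 7, 89; 12.0: 17, 81; 15.0: 25, 75
- birch (time / min: product / %, substrate / %): 3.00: 3, 100; 6.00: 4, 94; 8.00: 4, 98; 12.0: 4, 97; 15.0: 4, 97

(each reading ± 1.5 percentage points)

- the earlier runs were read with a standard deviation of 1.5 percentage points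
- what may be going on: substrate + free catalyst -> catalyst intermediate A; reagent + catalyst intermediate A <-> catalyst intermediate B; catalyst intermediate B -> catalyst intermediate C; free catalyst + impurity -> spent catalyst; catalyst intermediate C -> free catalyst + product; precatalyst <-> free catalyst
- percentages count the whole charge, also what has not yet gone in
- the earlier runs do not show what temperature does; that part of a forecast is a guess

- the flask that ends with the higher amount of product, in percent of the substrate charged, or "neither" when 2 percentage points or less lies between them (delta / eta / neither)
- final product, as a percentage of the substrate charged, in delta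
- final product, as a percentage of the substrate charged, in eta

Delta and eta have the same precatalyst and impurity charges, and so the same surviving share of 0.450: the fraction of the catalyst charge left unspent, in whichever form, once each impurity has removed one catalyst. The share is 0.633 in elm and 0 in birch. Taking the rate in proportion to surviving catalyst, delta and eta each hold about half of what elm holds, which gives 0.0122 /min of the charge at 10 °C.

Two extreme flasks bracket the answer. With warming taken to do nothing and elm's induction period kept, delta reaches 0.390 of the charge and eta 0.0488. With warming taken as enormous, both finish and the answer is neither. The earlier runs show nothing of temperature, so the real flasks lie between these, and counting hot minutes places them. At one common hot rate, eta's gain in its 12 min is reckoned at 0.600 of delta's gain in its 20.0 min, and delta's cold gain before the change of temperature is reckoned at 0.146 of the charge. This reckoning therefore commits to delta.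

The forecast gave delta, with 88 % for delta and 65 % for eta, and said “Delta's longer time should win”. The simulation gives 77.5 % for delta and 39.2 % for eta.

    substrate + free catalyst → catalyst intermediate A (k = 8.03 /M/s, Ea = 40.0 kJ/mol)
    reagent + catalyst intermediate A ⇌ catalyst intermediate B (K = 42.8 /M, k = 4.83 /M/s, Ea = 39.0 kJ/mol, ΔH = 5.00 kJ/mol)
    catalyst intermediate B → catalyst intermediate C (k = 13.0 /s, Ea = 72.0 kJ/mol)
    free catalyst + impurity → spent catalyst (k = 494 /M/s, Ea = 41.0 kJ/mol)
    catalyst intermediate C → free catalyst + product (k = 2.98 /s, Ea = 71.0 kJ/mol)
    precatalyst ⇌ free catalyst (K = 5.36, k = 0.00656 /s, Ea = 76.0 kJ/mol, ΔH = −48.0 kJ/mol)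
    (constants at 10 °C)

Delta's hot span of 20.0 min is 1.89 times the half-life of the slowest mode of the whole flask as it stands at 40.0 min, which is 10.6 min. Over that span the substrate in delta falls from 81.2 % to 22.4 %. Spent catalyst in delta stands at 55.0 % at 40.0 min, beside a surviving share of 0.450. A neighbour of delta charged with 0.600 of delta's impurity has a surviving share of 0.670, and it ends with 33.0 % spent catalyst and 90.4 % product.

The data are calculated for an exercise; the scatter is artificial.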